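**Plan**
- Retrosynthesis: the angelate and acetate C–O bonds are cut first, then the isobutenyl–C(=O) bond (alkenyllithium + δ-lactone), then the side-chain CH(CH3)–CH2 bond by a retro-Claisen that returns the ring oxygen to an allylic alcohol; the ring goes back to 4,4-dimethoxycyclohexa-2,5-dienone.
- Enabling feature: the ring carbon bearing the angelate oxygen, the adjacent ring CH and the exocyclic CH(CH3) are contiguous, and the CH2 to be attached is α to an oxygenated carbon. With a C=C drawn between the ring CH and the exocyclic carbon, this is an O–C–C=C / C=C–O Claisen array whose oxygen is the target's own ring oxygen.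
- Forward: the six-membered ring is present from the start; methyl by Cu-catalysed 1,4-addition, ethylidene by reductive aldol/dehydration, CBS reduction, ortho ester Claisen, hydroboration/lactonisation, isobutenyllithium, angeloylation, CBS reduction, acetylation, ketal hydrolysis/epimerisation, L-Selectride.
- Stereochemistry: the side-chain CH(CH3) comes from 1,3-chirality transfer from the CBS-set carbinol through the E-ethylidene group. The ring C–O and C–H centres come from syn hydroboration anti to a deliberately 5R (temporary) methyl, which also holds the C–O bond axial for the rearrangement and is epimerised to the equatorial position once the neighbouring ketone is unmasked.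
- The ring OH comes from equatorial hydride delivery, the side-chain carbinol from a second CBS reduction, the Z-enoate from angelic acid. Helpers removed later: ring C=C, ester oxidation level at the side-chain carbinol carbon, dimethyl ketal, temporary methyl configuration.

Key step: step 5

Remark: metal alkoxides, enolates and boron alkoxides that are only protonated or hydrolysed on work-up are not numbered; the lithium enolate of step 2 and the alkylborane of step 6 are numbered because a second reagent reacts with them.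

Step 1
Reactants: 1 4,4-dimethoxycyclohexa-2,5-dien-1-one
Product: 2 (5R)-4,4-dimethoxy-5-methylcyclohex-2-en-1-one
Conditions: Me2Zn (1.5 equiv), Cu(OTf)2 (2 mol%), BINOL-derived bis(1-phenylethyl)amine phosphoramidite (4 mol%, antipode giving the 5R adduct), PhMe, −25 °C; aq. work-up
Reagents that add atoms: dimethylzinc, C[Zn]C
Why: Copper/phosphoramidite-catalysed enantioselective 1,4-addition of a dialkylzinc to a benzoquinone monoketal (desymmetrisation of the two enone arms) is a known reaction type; the ligand antipode sets the methyl-bearing centre as 5R, and the zinc enolate formed should not add a second time.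

Step 2
Reactants: 2 (5R)-4,4-dimethoxy-5-methylcyclohex-2-en-1-one; 3 acetaldehyde
Product: 5 (5R)-2-(1-hydroxyethyl)-4,4-dimethoxy-5-methylcyclohexan-1-one (mixture at C2 and the carbinol carbon), via lithium enolate 4 (not isolated)
Conditions: L-Selectride (1.05 equiv), THF, −78 °C; then CH3CHO, −78 °C; H2O
Reagents that add atoms: none
Why: L-Selectride should add hydride 1,4 to the β-unsubstituted cyclohexenone, and the regiodefined enolate 4 is trapped by acetaldehyde (reductive aldol), so the two-carbon unit goes to C2 and not C6; both new centres are destroyed in step 3.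

Step 3
Reactants: 5 (5R)-2-(1-hydroxyethyl)-4,4-dimethoxy-5-methylcyclohexan-1-one
Product: 7 (2E,5R)-2-ethylidene-4,4-dimethoxy-5-methylcyclohexan-1-one, via mesylate 6 (not isolated)
Conditions: MsCl, Et3N, CH2Cl2, 0 °C; then DBU, rt
Reagents that add atoms: none
Why: Mesylation and E1cB elimination of a β-hydroxy ketone gives the exocyclic enone, and the E isomer (methyl anti to C=O) is the thermodynamic and usual product for 2-alkylidenecyclohexanones.

Step 4
Reactants: 7 (2E,5R)-2-ethylidene-4,4-dimethoxy-5-methylcyclohexan-1-one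
Product: 8 (1R,2E,5R)-2-ethylidene-4,4-dimethoxy-5-methylcyclohexan-1-ol
Conditions: (S)-Me-CBS (0.2 equiv), BH3·SMe2 (0.7 equiv), THF, −20 °C; MeOH
Reagents that add atoms: none
Why: Corey–Bakshi–Shibata reduction, with the fully substituted alkenyl carbon as the large group and the ring CH2 as the small one, should give the 1R alcohol under reagent control; hydride enters equatorially, so the OH is axial and trans to the equatorial methyl.

Step 5
Reactants: 8 (1R,2E,5R)-2-ethylidene-4,4-dimethoxy-5-methylcyclohexan-1-ol; 9 trimethyl orthoacetate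
Product: 12 methyl (3R)-3-[(4R)-5,5-dimethoxy-4-methylcyclohex-1-en-1-yl]butanoate, via mixed ortho ester 10 (not isolated), via ketene acetal 11 (not isolated)
Conditions: MeC(OMe)3 (8 equiv), EtCO2H (0.1 equiv), PhMe, 120 °C, sealed tube
Reagents that add atoms: none
Why: Acid-catalysed exchange gives mixed ortho ester 10, loss of methanol gives ketene acetal 11, and a concerted suprafacial [3,3] shift (Johnson ortho ester Claisen; closest precedent is 1,3-chirality transfer from ring allylic alcohols carrying an exocyclic ethylidene group, as used for steroid C20 centres) forms the CH(CH3)–CH2 bond while the ring C–O bond breaks and the double bond moves into the ring. No ring is closed; the six-atom O–C1–C2=CH / CH2=C(OMe) array is only the chair-like transition state. The new stereocentre is controlled by two substrate elements: the axial C1–O bond (1R) delivers the ketene acetal carbon to the same face of the exocyclic carbon from which oxygen departs, and the E geometry fixes the positions of H and CH3, so (1R, E) should give 3R. The step needs [3,3] to win over elimination and needs a single reacting conformer; the trans-1,3 relation of OH and equatorial methyl holds the C–O bond axial in the ground-state chair, and the vinylic H (not CH3) is syn to the carbinol carbon, so the transition state has no allylic strain. The closed vessel keeps methanol in the mixture so that the dimethyl ketal is not converted into an enol ether.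

Step 6
Reactants: 12 methyl (3R)-3-[(4R)-5,5-dimethoxy-4-methylcyclohex-1-en-1-yl]butanoate
Product: 15 (4R,4aS,7R,8aR)-6,6-dimethoxy-4,7-dimethyloctahydro-2H-chromen-2-one (trans-fused), via alkylborane 13 (not isolated), via hydroxy ester 14 (not isolated)
Conditions: BH3·THF (1.5 equiv), THF, 0 °C to rt; NaBO3·4H2O, H2O, rt; then PPTS (cat.), CH2Cl2, rt
Reagents that add atoms: sodium perborate, [Na+].[Na+].O[B-]1(O)OO[B-](O)(O)OO1
Why: Hydroboration–oxidation puts boron on the ring CH carbon and adds H and B syn, so OH and side chain are trans; attack should come anti to the ring methyl because the methyl-bearing face is shielded in both half-chairs (by the axial ketal OCH3 when the methyl is equatorial, by the axial CH3 itself, 1,3 to the carbon that takes boron, when it is not), and the diequatorial δ-hydroxy ester 14 lactonises.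

Step 7
Reactants: 15 (4R,4aS,7R,8aR)-6,6-dimethoxy-4,7-dimethyloctahydro-2H-chromen-2-one; 16 1-bromo-2-methylprop-1-ene
Product: 17 (6R)-6-[(1S,2R,4R)-2-hydroxy-5,5-dimethoxy-4-methylcyclohexyl]-2-methylhept-2-en-4-one
Conditions: 16 (1.3 equiv), t-BuLi (2.6 equiv), Et2O, −78 °C; then 15, THF, −78 °C; H2O
Reagents that add atoms: none
Why: One equivalent of an alkenyllithium adds to a δ-lactone at −78 °C to give a lactolate that only collapses on work-up, so the enone is released after the nucleophile is gone and the ring hydroxyl is freed in the same operation (the conjugated open-chain ketone is expected to be favoured over its hemiketal).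

Step 8
Reactants: 17 (6R)-6-[(1S,2R,4R)-2-hydroxy-5,5-dimethoxy-4-methylcyclohexyl]-2-methylhept-2-en-4-one; 18 angelic acid ((Z)-2-methylbut-2-enoic acid)
Product: 19 (1R,2S,5R)-4,4-dimethoxy-5-methyl-2-[(2R)-6-methyl-4-oxohept-5-en-2-yl]cyclohexyl (2Z)-2-methylbut-2-enoate
Conditions: 18 (2 equiv), 2,4,6-Cl3C6H2COCl, Et3N, PhMe, rt; then 17, PhMe, 80 °C
Reagents that add atoms: none
Why: Acylation by the mixed anhydride of angelic and 2,4,6-trichlorobenzoic acid without DMAP (Yamaguchi-type) is the established way to angeloylate hindered secondary alcohols without Z-to-E isomerisation to the tiglate.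

Step 9
Reactants: 19 (1R,2S,5R)-4,4-dimethoxy-5-methyl-2-[(2R)-6-methyl-4-oxohept-5-en-2-yl]cyclohexyl (2Z)-2-methylbut-2-enoate
Product: 20 (1R,2S,5R)-2-[(2R,4R)-4-hydroxy-6-methylhept-5-en-2-yl]-4,4-dimethoxy-5-methylcyclohexyl (2Z)-2-methylbut-2-enoate
Conditions: (S)-Me-CBS (0.5 equiv), catecholborane (1.5 equiv), PhMe, −78 °C; aq. NaHCO3
Reagents that add atoms: none
Why: CBS 1,2-reduction of the enone with catecholborane, the isobutenyl group acting as the large substituent, should give the 4R allylic alcohol under reagent control; the enoate ester and the ketal are inert at −78 °C.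

Step 10
Reactants: 20 (1R,2S,5R)-2-[(2R,4R)-4-hydroxy-6-methylhept-5-en-2-yl]-4,4-dimethoxy-5-methylcyclohexyl (2Z)-2-methylbut-2-enoate
Product: 21 (1R,2S,5R)-2-[(2R,4R)-4-acetoxy-6-methylhept-5-en-2-yl]-4,4-dimethoxy-5-methylcyclohexyl (2Z)-2-methylbut-2-enoate
Conditions: Ac2O, pyridine, rt
Reagents that add atoms: acetic anhydride, CC(=O)OC(C)=O
Why: Standard acetylation of the only free (secondary allylic) hydroxyl; DMAP is left out so that the angelate meets no nucleophilic catalyst.

Step 11
Reactants: 21 (1R,2S,5R)-2-[(2R,4R)-4-acetoxy-6-methylhept-5-en-2-yl]-4,4-dimethoxy-5-methylcyclohexyl (2Z)-2-methylbut-2-enoate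
Product: 23 (1R,2S,5S)-2-[(2R,4R)-4-acetoxy-6-methylhept-5-en-2-yl]-5-methyl-4-oxocyclohexyl (2Z)-2-methylbut-2-enoate, via axial-methyl ketone 22 (not isolated)
Conditions: PPTS (0.2 equiv), acetone/H2O 10:1, rt; then DBU (0.3 equiv), CH2Cl2, rt
Reagents that add atoms: water, O
Why: A dimethyl ketal is hydrolysed by PPTS in wet acetone under conditions that should leave the allylic acetate and the enoate alone, and the α-methyl ketone 22 (methyl axial) is then equilibrated through its enol(ate) to the equatorial 5S epimer 23, in which ester, side chain and methyl are all equatorial; no other ring centre is enolisable.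

Step 12
Reactants: 23 (1R,2S,5S)-2-[(2R,4R)-4-acetoxy-6-methylhept-5-en-2-yl]-5-methyl-4-oxocyclohexyl (2Z)-2-methylbut-2-enoate
Product: 24 (1R,2S,4R,5S)-2-[(2R,4R)-4-acetoxy-6-methylhept-5-en-2-yl]-4-hydroxy-5-methylcyclohexyl (2Z)-2-methylbut-2-enoate (CNP0237033.1)
Conditions: L-Selectride (1.1 equiv), THF, −78 °C; H2O
Reagents that add atoms: none
Why: L-Selectride attacks a 2-methylcyclohexanone from the equatorial direction and should give the axial alcohol cis to the methyl (4R), and at −78 °C a ketone is reduced much faster than an acetate or a β-substituted enoate.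

**Compound list**
1 | 4,4-dimethoxycyclohexa-2,5-dien-1-one | COC1(OC)C=CC(=O)C=C1 | starting material
2 | (5R)-4,4-dimethoxy-5-methylcyclohex-2-en-1-one | O=C1C[C@@H](C)C(OC)(OC)C=C1 | intermediate
3 | acetaldehyde | CC=O | starting material
4 | lithium (5R)-4,4-dimethoxy-5-methylcyclohex-1-en-1-olate | [Li+].[O-]C1=CCC(OC)(OC)[C@H](C)C1 | intermediate
5 | (5R)-2-(1-hydroxyethyl)-4,4-dimethoxy-5-methylcyclohexan-1-one (diastereomer mixture) | CC(O)C1CC(OC)(OC)[C@H](C)CC1=O | intermediate
6 | 1-[(4R)-5,5-dimethoxy-4-methyl-2-oxocyclohexyl]ethyl methanesulfonate (diastereomer mixture) | CC(OS(C)(=O)=O)C1CC(OC)(OC)[C@H](C)CC1=O | intermediate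
7 | (2E,5R)-2-ethylidene-4,4-dimethoxy-5-methylcyclohexan-1-one | C/C=C1/C(=O)C[C@@H](C)C(OC)(OC)C1 | intermediate
8 | (1R,2E,5R)-2-ethylidene-4,4-dimethoxy-5-methylcyclohexan-1-ol | C/C=C1/[C@H](O)C[C@@H](C)C(OC)(OC)C1 | intermediate
9 | trimethyl orthoacetate (1,1,1-trimethoxyethane) | COC(C)(OC)OC | starting material
10 | (1R,2E,5R)-1-(1,1-dimethoxyethoxy)-2-ethylidene-4,4-dimethoxy-5-methylcyclohexane | C/C=C1/[C@H](OC(C)(OC)OC)C[C@@H](C)C(OC)(OC)C1 | intermediate
11 | (1R,2E,5R)-2-ethylidene-4,4-dimethoxy-1-[(1-methoxyethenyl)oxy]-5-methylcyclohexane | C/C=C1/[C@H](OC(=C)OC)C[C@@H](C)C(OC)(OC)C1 | intermediate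
12 | methyl (3R)-3-[(4R)-5,5-dimethoxy-4-methylcyclohex-1-en-1-yl]butanoate | COC(=O)C[C@@H](C)C1=CC[C@@H](C)C(OC)(OC)C1 | intermediate
13 | methyl (3R)-3-[(1R,2R,4R)-2-boranyl-5,5-dimethoxy-4-methylcyclohexyl]butanoate | B[C@@H]1C[C@@H](C)C(OC)(OC)C[C@H]1[C@H](C)CC(=O)OC | intermediate
14 | methyl (3R)-3-[(1S,2R,4R)-2-hydroxy-5,5-dimethoxy-4-methylcyclohexyl]butanoate | O[C@@H]1C[C@@H](C)C(OC)(OC)C[C@H]1[C@H](C)CC(=O)OC | intermediate
15 | (4R,4aS,7R,8aR)-6,6-dimethoxy-4,7-dimethyloctahydro-2H-chromen-2-one | O1[C@@H]2C[C@@H](C)C(OC)(OC)C[C@H]2[C@H](C)CC1=O | intermediate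
16 | 1-bromo-2-methylprop-1-ene | CC(C)=CBr | starting material
17 | (6R)-6-[(1S,2R,4R)-2-hydroxy-5,5-dimethoxy-4-methylcyclohexyl]-2-methylhept-2-en-4-one | O[C@@H]1C[C@@H](C)C(OC)(OC)C[C@H]1[C@H](C)CC(=O)C=C(C)C | intermediate
18 | angelic acid, (Z)-2-methylbut-2-enoic acid | C/C=C(/C)C(=O)O | starting material
19 | (1R,2S,5R)-4,4-dimethoxy-5-methyl-2-[(2R)-6-methyl-4-oxohept-5-en-2-yl]cyclohexyl (2Z)-2-methylbut-2-enoate | C/C=C(/C)C(=O)O[C@@H]1C[C@@H](C)C(OC)(OC)C[C@H]1[C@H](C)CC(=O)C=C(C)C | intermediate
20 | (1R,2S,5R)-2-[(2R,4R)-4-hydroxy-6-methylhept-5-en-2-yl]-4,4-dimethoxy-5-methylcyclohexyl (2Z)-2-methylbut-2-enoate | C/C=C(/C)C(=O)O[C@@H]1C[C@@H](C)C(OC)(OC)C[C@H]1[C@H](C)C[C@H](C=C(C)C)O | intermediate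
21 | (1R,2S,5R)-2-[(2R,4R)-4-acetoxy-6-methylhept-5-en-2-yl]-4,4-dimethoxy-5-methylcyclohexyl (2Z)-2-methylbut-2-enoate | C/C=C(/C)C(=O)O[C@@H]1C[C@@H](C)C(OC)(OC)C[C@H]1[C@H](C)C[C@H](C=C(C)C)OC(C)=O | intermediate
22 | (1R,2S,5R)-2-[(2R,4R)-4-acetoxy-6-methylhept-5-en-2-yl]-5-methyl-4-oxocyclohexyl (2Z)-2-methylbut-2-enoate (methyl axial) | C/C=C(/C)C(=O)O[C@@H]1C[C@@H](C)C(=O)C[C@H]1[C@H](C)C[C@H](C=C(C)C)OC(C)=O | intermediate
23 | (1R,2S,5S)-2-[(2R,4R)-4-acetoxy-6-methylhept-5-en-2-yl]-5-methyl-4-oxocyclohexyl (2Z)-2-methylbut-2-enoate | C/C=C(/C)C(=O)O[C@@H]1C[C@H](C)C(=O)C[C@H]1[C@H](C)C[C@H](C=C(C)C)OC(C)=O | intermediate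
24 | (1R,2S,4R,5S)-2-[(2R,4R)-4-acetoxy-6-methylhept-5-en-2-yl]-4-hydroxy-5-methylcyclohexyl (2Z)-2-methylbut-2-enoate | C/C=C(/C)C(=O)O[C@@H]1C[C@H](C)[C@H](O)C[C@H]1[C@H](C)C[C@H](C=C(C)C)OC(C)=O | target

Total step count: 12. Longest linear sequence: 12 steps (1 to 24; all other inputs are commercial).

**Steps most likely to fail**

1. Step 6: poor facial selectivity in the hydroboration. Attack syn to the ring methyl would give the diastereomeric trans-lactone, which cannot be corrected later because thermodynamic control in this series favours the wrong ring. Fallback, setting out from 12: substrate control is replaced by reagent control. Monoisopinocampheylborane made from (−)-α-pinene is used (the antipode that, by analogy with 1-methylcyclohexene, should give the (1R,2R)-type trans-2-alkylcycloalkanol) and gives the mixed borane F1. Perborate oxidation gives 14, and PPTS closes it to the lactone, coming back to the route at 15.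

2. Step 11: loss or allylic transposition of the secondary allylic acetate during acidic unmasking, or incomplete equilibration of the methyl group with base-sensitive esters present. Fallback, setting out from 15: the ketone is unmasked and corrected at the robust lactone stage. 1 M HCl/THF gives the axial-methyl keto lactone F2, and DBU equilibrates it to the equatorial epimer F3. L-Selectride gives the axial alcohol F4, and TESOTf/2,6-lutidine gives the silyl ether F5. 2-Methylprop-1-enyllithium gives the hydroxy enone F6, and mixed-anhydride angeloylation gives F7. CBS reduction gives the allylic alcohol F8, and Ac2O/pyridine gives the acetate F9. HF·pyridine in THF/pyridine removes the silyl group and comes back to the route at 24.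

3. Step 9: insufficient facial discrimination by the CBS catalyst between the CH2 and isobutenyl flanks, giving an epimer mixture at the side-chain carbinol. Fallback, setting out from 19: Luche reduction (NaBH4, CeCl3, MeOH) without stereocontrol, then chromatographic separation of 20 from its 4S epimer F10. 20 goes on through step 10, and F10 is converted into the same acetate by Mitsunobu reaction with acetic acid (PPh3, DIAD), which inverts the carbinol centre, coming back to the route at 21.

**Further compounds**
F1 | step 6 | methyl (3R)-3-[(1R,2R,4R)-2-(isopinocampheylboranyl)-5,5-dimethoxy-4-methylcyclohexyl]butanoate (isopinocampheyl from (−)-α-pinene) | C[C@@H]1[C@@H](B[C@@H]3C[C@@H](C)C(OC)(OC)C[C@H]3[C@H](C)CC(=O)OC)C[C@H]2C[C@@H]1C2(C)C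
F2 | step 11 | (4R,4aS,7R,8aR)-4,7-dimethylhexahydro-2H-chromene-2,6(3H)-dione (methyl axial) | O1[C@@H]2C[C@@H](C)C(=O)C[C@H]2[C@H](C)CC1=O
F3 | step 11 | (4R,4aS,7S,8aR)-4,7-dimethylhexahydro-2H-chromene-2,6(3H)-dione | O1[C@@H]2C[C@H](C)C(=O)C[C@H]2[C@H](C)CC1=O
F4 | step 11 | (4R,4aS,6R,7S,8aR)-6-hydroxy-4,7-dimethyloctahydro-2H-chromen-2-one | O1[C@@H]2C[C@H](C)[C@H](O)C[C@H]2[C@H](C)CC1=O
F5 | step 11 | (4R,4aS,6R,7S,8aR)-4,7-dimethyl-6-(triethylsilyloxy)octahydro-2H-chromen-2-one | O1[C@@H]2C[C@H](C)[C@H](O[Si](CC)(CC)CC)C[C@H]2[C@H](C)CC1=O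
F6 | step 11 | (6R)-6-[(1S,2R,4S,5R)-2-hydroxy-4-methyl-5-(triethylsilyloxy)cyclohexyl]-2-methylhept-2-en-4-one | O[C@@H]1C[C@H](C)[C@H](O[Si](CC)(CC)CC)C[C@H]1[C@H](C)CC(=O)C=C(C)C
F7 | step 11 | angelate of F6 at the ring hydroxyl | C/C=C(/C)C(=O)O[C@@H]1C[C@H](C)[C@H](O[Si](CC)(CC)CC)C[C@H]1[C@H](C)CC(=O)C=C(C)C
F8 | step 11 | (4R)-allylic alcohol from F7 | C/C=C(/C)C(=O)O[C@@H]1C[C@H](C)[C@H](O[Si](CC)(CC)CC)C[C@H]1[C@H](C)C[C@H](C=C(C)C)O
F9 | step 11 | triethylsilyl ether of 24 at the ring hydroxyl | C/C=C(/C)C(=O)O[C@@H]1C[C@H](C)[C@H](O[Si](CC)(CC)CC)C[C@H]1[C@H](C)C[C@H](C=C(C)C)OC(C)=O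
F10 | step 9 | (1R,2S,5R)-2-[(2R,4S)-4-hydroxy-6-methylhept-5-en-2-yl]-4,4-dimethoxy-5-methylcyclohexyl (2Z)-2-methylbut-2-enoate | C/C=C(/C)C(=O)O[C@@H]1C[C@@H](C)C(OC)(OC)C[C@H]1[C@H](C)C[C@@H](C=C(C)C)O
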